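Atom labels used throughout: tetrahydrofuran ring O1, C2 (aryl), C3, C4, C5; C9 is the oxymethyl carbon on C3, C7' the benzylic carbon on C4. Ar = 3-methoxy-4-(triisopropylsilyloxy)phenyl; TIPS = triisopropylsilyl; TBS = tert-butyldimethylsilyl.

## The problem

The target is the C9 caffeate of a 2-aryl-4-benzyl-3-(hydroxymethyl)tetrahydrofuran lignan with (2R,3S,4S) configuration. Its three stereocentres are contiguous on one five-membered ring: the aryl group on C2 is trans to C9, while C9 and C7' are cis. The cis pair on C3–C4 is the hard part, because introducing a substituent next to an existing one on a five-membered ring normally delivers it trans. C2 is easier: it is a benzylic ether carbon that can be set under the influence of C3. The same benzylic C2–O1 bond, flanked by an electron-rich aryl ring, is fragile towards strong acid and forcing hydrogenolysis. The caffeate is an acrylate-type ester of an oxidisable catechol, so it has to be attached late and unmasked under buffered, non-basic conditions, and four phenols need protection that falls in one operation. Only one stereocentre needs an external source: C4 can control C3 if the two become a ring fusion, and the resulting bicycle can control C2. What makes this possible is that C9 and C7' lie on the same face of the C3–C4 bond and are both oxidisable; joining them through oxygen (C9 as carbonyl, C7' as benzylic C–O) gives a γ-lactone fused to the tetrahydrofuran, and two fused five-membered rings can only be cis-fused.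

## Retrosynthesis

**Ester and silyl ethers.** The C9–O acyl bond and the four phenolic O–H bonds are formed last. Cutting the ester of 21 (through its silylated form 20) gives primary alcohol 16 and the bis-silylated cinnamic acid 19. Keeping all phenols masked until after esterification means only one hydroxyl can be acylated, whereas acylating a free triphenol would leave the site to chance. The forward reactions asked for are a carbodiimide esterification of a primary alcohol and a buffered fluoride desilylation that spares a cinnamate. Acid 19 comes from caffeic acid 17 by persilylation and cleavage of the silyl ester 18.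

**Temporary lactone.** In 16, C9 is taken back to the carboxylic acid 15, and the C7'–H bond is replaced by a bond from C7' to the carboxyl oxygen. This gives the furofuranone 14, in which the difficult cis relationship on C3–C4 has become a ring fusion. The cut is preferred over carrying the benzyl group intact, because the C7' oxygen is also the handle that lets the lactone be built by an aldol reaction. Forward, this requires hydrogenolysis of a benzylic acyloxy C–O bond next to a benzylic ether, followed by hydride reduction of the acid.

**C2–C3 bond (key cut).** Cutting C2–C3 of 14 gives a lactone nucleophile at C3 and an oxocarbenium ion at C2, joined through O1–C5–C4, i.e. the mixed acetal 11 (reacting through 12 and 13). The neighbouring cut, O1–C2, would require an intermolecular aldol at C3 of this lactone first. That aldol would place C2 anti to the C4 substituent, and the ether closure would then demand a trans-fused bicycle. Tethering the electrophile to C4 through C5 and O1 reverses this preference: the new bond has to form on the face that carries C5. The precursor 11 has two stereocentres instead of four and one ring instead of two. The forward reaction must ionise the acetal at the methoxy group, close a five-membered ring onto an oxocarbenium ion in the endo sense, and place the C2 aryl group on the convex face.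

**Acetal C–O bond.** Mixed acetal 11 is cut at the acetal carbon–oxygen bond into hydroxymethyl lactone 10 and dimethyl acetal 3. An acetal is preferred to an ester-derived precursor because the lactone would not survive the hydride needed to convert an ester into an α-acyloxy ether. The forward reaction is a transacetalisation that must stop at mono-exchange.

**Lactone and its two stereocentres.** Alcohol 10 is the reduction product of aryl paraconic acid 9, which comes from imide 8 by auxiliary cleavage. Imide 8 is the lactonised form of syn-aldol adduct 7, so the cut is C4–C7' (aldol) plus the lactone C–O bond, giving succinate imide 6 and aldehyde 2. An auxiliary aldol is preferred to a racemic anhydride condensation followed by resolution, which would discard half of the material. A syn aldol maps onto the trans lactone, and the aldol sets C4 absolutely. C7' is only a relay centre and is erased later.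

**Starting materials.** Imide 6 comes from oxazolidinone 4 and acid chloride 5. Aldehyde 2 and acetal 3 both come from vanillin 1, so both aryl rings of the lignan have the same origin.

## Roads not taken

**Alternative 1:** Cut C4–C7' and C2–C3 in one operation. The lithiated dithiane A2 adds to the β-carbon of the chiral menthyloxy butenolide A1, and the resulting enolate is trapped by aldehyde A3 to give A4. The acetal centre of A1 steers the first addition, and the second follows trans to it.
- Merits: three simple pieces are joined, two C–C bonds are made and C3 and C4 are set in a single step. The rest is reduction, cationic O1–C2 closure, desulfurisation and acylation. At roughly nine operations this road is shorter than the chosen one (thirteen), and that advantage is real.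
- Weak points for this target: A1 is needed with the dextrorotatory menthyl group, the antipode of the cheap natural auxiliary. The sulfur has to be removed with nickel next to a benzylic ether and aryl silyl ethers. C2 is set only at the end, by cationic closure of an open-chain triol. The aldol trapping of a hindered enolate by an electron-rich aldehyde is reversible.
- Against this, the chosen plan uses a recoverable auxiliary available in either hand, avoids stoichiometric sulfur and nickel, and sets C3 by ring fusion and C2 inside a rigid bicycle.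

**Alternative 2:** Cut C3–C9. The bromomethylsilyl ether A5 gives a silylmethyl radical that attacks C3 of the dihydrofuran in a six-membered endo closure; a tin hydride then reduces the C4 radical to give A6. C9 is later unmasked by Tamao oxidation.
- Merits: C9 arrives as a one-carbon unit at the right oxidation level, and no Lewis acid comes near the benzylic ether.
- Weak points: the face of attack at C3 is governed only by the neighbouring C2 aryl group. Hydrogen delivery to C4 must give a 6/5 fusion that, unlike a 5/5 fusion, is not obliged to be cis. A5 needs its own enantioselective synthesis. After oxidation a free benzylic hydroxyl on C7' has to be removed beside the benzylic ether at C2, which is harder than cleaving the acyloxy group of 14.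
- The chosen plan meets the same chemoselectivity question at C7' in a more favourable form, and it does not rely on two independent facial selectivities. Alternative 2 is judged longer and less controlled.

**Alternative 3:** Cut C4–C5. The selenomethyl ether A7 of an anti homopropargylic alcohol gives an O–CH2 radical that adds to the alkyne in a 5-exo-dig closure, producing the benzylidene tetrahydrofuran A8. Hydrogenation of the exocyclic alkene then has to set C4.
- Merits: C2 and C3 are set in acyclic chemistry before ring closure. C9 is carried as a protected alcohol throughout and C7' never bears oxygen, so the hydrogenolysis and acid reduction of the chosen plan (steps 9 and 10) are unnecessary. In redox economy after the key step this road is better.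
- Weak points: C4 is created last, by heterogeneous hydrogenation of a flexible monocycle with one substituent on each face, under conditions that also threaten the C2–O1 bond. A7 needs its own stereoselective synthesis, and tin and selenium reagents are required.
- The chosen plan pays two extra redox steps but obtains the C3/C4 cis relationship as a geometric necessity, not from a facial preference.

Key step: step 8

Assumption: (R)-4-benzyl-1,3-oxazolidin-2-one (4) and methyl 4-chloro-4-oxobutanoate (5) are purchased; the acetal carbon of 11 is carried as both epimers, since it becomes trigonal in step 8.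

## Route

Step 1
Reactants: 1 vanillin (4-hydroxy-3-methoxybenzaldehyde)
Product: 2 3-methoxy-4-(triisopropylsilyloxy)benzaldehyde
Conditions: i-Pr3SiCl, imidazole, DMF, rt
Reagents that add atoms: triisopropylsilyl chloride, CC(C)[Si](Cl)(C(C)C)C(C)C
Why: Standard phenol silylation; the TIPS ether is chosen because it should withstand the basic peroxide of step 5 and the silyl triflate of step 8 better than a smaller silyl ether and still falls to fluoride in step 13.

Step 2
Reactants: 2 3-methoxy-4-(triisopropylsilyloxy)benzaldehyde
Product: 3 ArCH(OMe)2, 4-(dimethoxymethyl)-2-methoxy-1-(triisopropylsilyloxy)benzene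
Conditions: HC(OMe)3, MeOH, PPTS (cat.), rt; Et3N quench
Reagents that add atoms: trimethyl orthoformate, COC(OC)OC; methanol, CO
Why: Acid-catalysed acetalisation driven by the orthoester as water scavenger; the aryl silyl ether is stable to pyridinium tosylate.

Step 3
Reactants: 4 (R)-4-benzyl-1,3-oxazolidin-2-one; 5 methyl 4-chloro-4-oxobutanoate
Product: 6 methyl 4-[(4R)-4-benzyl-2-oxo-1,3-oxazolidin-3-yl]-4-oxobutanoate
Conditions: n-BuLi, THF, −78 °C; then 5, −78 → 0 °C
Reagents that add atoms: none
Why: N-acylation of the lithiated oxazolidinone by an acid chloride, the usual entry to Evans imides; the methyl ester is untouched at low temperature.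

Step 4
Reactants: 6 methyl 4-[(4R)-4-benzyl-2-oxo-1,3-oxazolidin-3-yl]-4-oxobutanoate; 2 3-methoxy-4-(triisopropylsilyloxy)benzaldehyde
Product: 8 (4R)-4-benzyl-3-[(2R,3R)-2-Ar-5-oxooxolane-3-carbonyl]-1,3-oxazolidin-2-one (trans lactone), via syn-aldol adduct 7 (not isolated)
Conditions: Bu2BOTf, i-Pr2NEt, CH2Cl2, 0 °C; then 2, −78 → 0 °C; pH 7 buffer, MeOH, H2O2; then PPTS (cat.), CH2Cl2, rt
Reagents that add atoms: none
Why: Evans syn aldol through the Z-boron enolate and a Zimmerman–Traxler chair: the (R)-benzyl group blocks one enolate face, which fixes the future C4 as (R) in 7, and the closed transition state gives the syn (R) carbinol at C7'. The carbinol then lactonises onto the methyl ester (5-exo-trig) with retention at both centres, and a syn aldol maps onto the trans lactone.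

Step 5
Reactants: 8 (4R)-4-benzyl-3-[(2R,3R)-2-Ar-5-oxooxolane-3-carbonyl]-1,3-oxazolidin-2-one
Product: 9 (2R,3R)-2-Ar-5-oxooxolane-3-carboxylic acid (trans aryl paraconic acid)
Conditions: LiOH, H2O2, THF–H2O, 0 °C; Na2SO3; 1 M HCl
Reagents that add atoms: hydrogen peroxide, OO
Why: Hydroperoxide cleaves the exocyclic imide carbonyl selectively and frees the auxiliary for recovery; any lactone opened by base recloses on acidification, and the centre α to the carboxylate does not epimerise at 0 °C.

Step 6
Reactants: 9 (2R,3R)-2-Ar-5-oxooxolane-3-carboxylic acid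
Product: 10 (4S,5R)-4-(hydroxymethyl)-5-Ar-oxolan-2-one
Conditions: BH3·SMe2, THF, 0 °C → rt; MeOH
Reagents that add atoms: none
Why: Borane reduces a carboxylic acid much faster than a lactone, the standard conversion of paraconic acids into β-hydroxymethyl lactones; the medium is never basic, so the alcohol should not translactonise.

Step 7
Reactants: 10 (4S,5R)-4-(hydroxymethyl)-5-Ar-oxolan-2-one; 3 ArCH(OMe)2
Product: 11 (4S,5R)-4-{[methoxy(Ar)methoxy]methyl}-5-Ar-oxolan-2-one (mixed methyl acetal, both epimers at the acetal carbon)
Conditions: 3 (3 equiv), PPTS (cat.), 5 Å MS, PhMe, rt → 40 °C; Et3N; Et3N-deactivated silica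
Reagents that add atoms: none
Why: Acid-catalysed transacetalisation; excess dimethyl acetal and uptake of methanol by the sieves should push the equilibrium to mono-exchange, and the lactone and silyl ethers tolerate the mild acid.

Step 8
Reactants: 11 (4S,5R)-4-{[methoxy(Ar)methoxy]methyl}-5-Ar-oxolan-2-one
Product: 14 (3R,3aS,6R,6aR)-3,6-di-Ar-tetrahydro-1H,3H-furo[3,4-c]furan-1-one (cis-fused furofuranone, both aryl groups on the convex face), via silyl ketene acetal 12 (not isolated), via oxocarbenium triflate 13 (not isolated)
Conditions: LiN(SiMe3)2, THF, −78 °C, then Me3SiCl; pentane, filter; then Me3SiOTf (0.2 equiv), 2,6-di-tert-butyl-4-methylpyridine, CH2Cl2 (0.01 M), −78 → −40 °C; pyridine quench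
Reagents that add atoms: none
Why: Enolisation of the lactone and O-silylation give silyl ketene acetal 12; catalytic Me3SiOTf then removes the methoxy group of the mixed acetal as MeOSiMe3 and leaves the aryl-stabilised (E)-oxocarbenium ion 13, whose carbon C2 is attacked by the ketene acetal carbon C3 with return of the silyl group to triflate. The closest known reaction type is the silyl triflate-catalysed Mukaiyama aldol-type addition of silyl ketene acetals to acetals, run here within one molecule. The tetrahydrofuran closes in a 5-(enolexo)-endo-trig mode (O1=C2 inside the new ring, C3=C9 outside it); this mode is poor for neutral acceptors but established for oxocarbenium ions, as in the ring-forming step of the Petasis–Ferrier rearrangement of 4-methylene-1,3-dioxolanes. C3 is set by C4: the three-atom tether C4–C5–O1 lets C2 reach only the face of C3 that carries C5, and a bicyclo[3.3.0] skeleton cannot be trans-fused, so C9 and C7' end up cis. C2 is set by the bicyclic transition state: the (E)-oxocarbenium ion lies below C3–C4 with O1 at the outer flap of the envelope, so its aryl group points away from the ketene acetal and should land on the convex face, trans to C9. The step needs ionisation at the methoxy oxygen and not at the tether oxygen; the methoxy group is the less hindered donor, wrong-way ionisation is reversible, and high dilution leaves only the intramolecular capture productive. At −78 °C the aryl silyl ethers, the benzylic lactone C–O bond and the C4 centre should not be touched, and C7', even if it were to leak, is erased in step 9.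

Step 9
Reactants: 14 (3R,3aS,6R,6aR)-3,6-di-Ar-tetrahydro-1H,3H-furo[3,4-c]furan-1-one
Product: 15 (2R,3R,4S)-2-Ar-4-(ArCH2)-oxolane-3-carboxylic acid
Conditions: H2 (1 atm), 10% Pd/C, Et3N (1.1 equiv), EtOAc–MeOH, rt; 1 M HCl wash
Reagents that add atoms: none
Why: Hydrogenolysis of a benzylic C–O bond: acyloxy leaves from palladium far more readily than alkoxy, and the amine further retards benzyl ether cleavage, so the lactone C7'–O bond should break while C2–O1 stays. C7' becomes a methylene group, and C2, C3 and C4 are not involved.

Step 10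
Reactants: 15 (2R,3R,4S)-2-Ar-4-(ArCH2)-oxolane-3-carboxylic acid
Product: 16 [(2R,3S,4S)-2-Ar-4-(ArCH2)-oxolan-3-yl]methanol
Conditions: BH3·SMe2, THF, 0 °C → rt; MeOH
Reagents that add atoms: none
Why: Chemoselective borane reduction of the acid; no base is present, so C3 (α to the carboxyl and cis to the C4 substituent) cannot epimerise, and ethers and silyl ethers are inert.

Step 11
Reactants: 17 caffeic acid, (E)-3-(3,4-dihydroxyphenyl)prop-2-enoic acid
Product: 19 (E)-3-[3,4-bis(tert-butyldimethylsilyloxy)phenyl]prop-2-enoic acid, via silyl ester 18 (not isolated)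
Conditions: t-BuMe2SiCl, imidazole, DMF, rt; then K2CO3, THF–MeOH–H2O, rt; 1 M HCl to pH 4
Reagents that add atoms: tert-butyldimethylsilyl chloride, CC(C)(C)[Si](C)(C)Cl
Why: Persilylation followed by selective cleavage of the much more labile silyl ester, the usual preparation of O-silylated hydroxycinnamic acids; brief carbonate treatment leaves the aryl silyl ethers.

Step 12
Reactants: 16 [(2R,3S,4S)-2-Ar-4-(ArCH2)-oxolan-3-yl]methanol; 19 (E)-3-[3,4-bis(tert-butyldimethylsilyloxy)phenyl]prop-2-enoic acid
Product: 20 [(2R,3S,4S)-2-Ar-4-(ArCH2)-oxolan-3-yl]methyl (E)-3-[3,4-bis(tert-butyldimethylsilyloxy)phenyl]prop-2-enoate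
Conditions: EDC·HCl, DMAP, CH2Cl2, 0 °C → rt
Reagents that add atoms: none
Why: Steglich esterification of the only free hydroxyl, a primary alcohol; the conditions are neutral, so the benzylic ether, the stereocentres and the alkene geometry are preserved.

Step 13
Reactants: 20 [(2R,3S,4S)-2-Ar-4-(ArCH2)-oxolan-3-yl]methyl (E)-3-[3,4-bis(tert-butyldimethylsilyloxy)phenyl]prop-2-enoate
Product: 21 [(2R,3S,4S)-2-(4-hydroxy-3-methoxyphenyl)-4-[(4-hydroxy-3-methoxyphenyl)methyl]oxolan-3-yl]methyl (E)-3-(3,4-dihydroxyphenyl)prop-2-enoate
Conditions: Bu4NF, AcOH, THF, 0 °C → rt; pH 5 buffer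
Reagents that add atoms: none
Why: Fluoride cleaves aryl silyl ethers rapidly; acetic acid keeps the liberated phenols and catechol protonated, which protects the cinnamate from phenoxide-mediated cleavage and the catechol from air oxidation.

## Compound list

1 | vanillin, 4-hydroxy-3-methoxybenzaldehyde | COc1cc(C=O)ccc1O | starting material
2 | 3-methoxy-4-(triisopropylsilyloxy)benzaldehyde | COc1cc(C=O)ccc1O[Si](C(C)C)(C(C)C)C(C)C | intermediate
3 | 4-(dimethoxymethyl)-2-methoxy-1-(triisopropylsilyloxy)benzene | COc1cc(C(OC)OC)ccc1O[Si](C(C)C)(C(C)C)C(C)C | intermediate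
4 | (R)-4-benzyl-1,3-oxazolidin-2-one | O=C1N[C@H](Cc2ccccc2)CO1 | starting material
5 | methyl 4-chloro-4-oxobutanoate | COC(=O)CCC(Cl)=O | starting material
6 | methyl 4-[(4R)-4-benzyl-2-oxo-1,3-oxazolidin-3-yl]-4-oxobutanoate | COC(=O)CCC(=O)N1[C@H](Cc2ccccc2)COC1=O | intermediate
7 | methyl (3R)-4-[(4R)-4-benzyl-2-oxo-1,3-oxazolidin-3-yl]-3-{(R)-hydroxy[3-methoxy-4-(triisopropylsilyloxy)phenyl]methyl}-4-oxobutanoate (syn aldol adduct) | COC(=O)C[C@H]([C@@H](O)c1ccc(O[Si](C(C)C)(C(C)C)C(C)C)c(OC)c1)C(=O)N1[C@H](Cc2ccccc2)COC1=O | intermediate (not isolated)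
8 | (4R)-4-benzyl-3-{(2R,3R)-2-[3-methoxy-4-(triisopropylsilyloxy)phenyl]-5-oxooxolane-3-carbonyl}-1,3-oxazolidin-2-one | COc1cc([C@@H]2OC(=O)C[C@H]2C(=O)N2[C@H](Cc3ccccc3)COC2=O)ccc1O[Si](C(C)C)(C(C)C)C(C)C | intermediate
9 | (2R,3R)-2-[3-methoxy-4-(triisopropylsilyloxy)phenyl]-5-oxooxolane-3-carboxylic acid | COc1cc([C@@H]2OC(=O)C[C@H]2C(=O)O)ccc1O[Si](C(C)C)(C(C)C)C(C)C | intermediate
10 | (4S,5R)-4-(hydroxymethyl)-5-[3-methoxy-4-(triisopropylsilyloxy)phenyl]oxolan-2-one | COc1cc([C@@H]2OC(=O)C[C@H]2CO)ccc1O[Si](C(C)C)(C(C)C)C(C)C | intermediate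
11 | (4S,5R)-4-({methoxy[3-methoxy-4-(triisopropylsilyloxy)phenyl]methoxy}methyl)-5-[3-methoxy-4-(triisopropylsilyloxy)phenyl]oxolan-2-one (both acetal epimers) | COc1cc([C@@H]2OC(=O)C[C@H]2COC(OC)c2ccc(O[Si](C(C)C)(C(C)C)C(C)C)c(OC)c2)ccc1O[Si](C(C)C)(C(C)C)C(C)C | intermediate
12 | (2R,3S)-3-({methoxy[3-methoxy-4-(triisopropylsilyloxy)phenyl]methoxy}methyl)-2-[3-methoxy-4-(triisopropylsilyloxy)phenyl]-5-(trimethylsilyloxy)-2,3-dihydrofuran (silyl ketene acetal of 11) | COc1cc([C@@H]2OC(O[Si](C)(C)C)=C[C@H]2COC(OC)c2ccc(O[Si](C(C)C)(C(C)C)C(C)C)c(OC)c2)ccc1O[Si](C(C)C)(C(C)C)C(C)C | intermediate (not isolated)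
13 | (E)-oxocarbenium triflate formed from 12 by loss of methoxide: O-{[(2R,3S)-2-aryl-5-(trimethylsilyloxy)-2,3-dihydrofuran-3-yl]methyl} arylmethylideneoxonium trifluoromethanesulfonate | COc1cc([C@@H]2OC(O[Si](C)(C)C)=C[C@H]2C/[O+]=C/c2ccc(O[Si](C(C)C)(C(C)C)C(C)C)c(OC)c2)ccc1O[Si](C(C)C)(C(C)C)C(C)C.[O-]S(=O)(=O)C(F)(F)F | intermediate (not isolated)
14 | (3R,3aS,6R,6aR)-3,6-bis[3-methoxy-4-(triisopropylsilyloxy)phenyl]tetrahydro-1H,3H-furo[3,4-c]furan-1-one | COc1cc([C@@H]2OC(=O)[C@H]3[C@H](c4ccc(O[Si](C(C)C)(C(C)C)C(C)C)c(OC)c4)OC[C@@H]23)ccc1O[Si](C(C)C)(C(C)C)C(C)C | intermediate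
15 | (2R,3R,4S)-2-[3-methoxy-4-(triisopropylsilyloxy)phenyl]-4-[3-methoxy-4-(triisopropylsilyloxy)benzyl]oxolane-3-carboxylic acid | COc1cc(C[C@@H]2CO[C@@H](c3ccc(O[Si](C(C)C)(C(C)C)C(C)C)c(OC)c3)[C@@H]2C(=O)O)ccc1O[Si](C(C)C)(C(C)C)C(C)C | intermediate
16 | {(2R,3S,4S)-2-[3-methoxy-4-(triisopropylsilyloxy)phenyl]-4-[3-methoxy-4-(triisopropylsilyloxy)benzyl]oxolan-3-yl}methanol | COc1cc(C[C@@H]2CO[C@@H](c3ccc(O[Si](C(C)C)(C(C)C)C(C)C)c(OC)c3)[C@@H]2CO)ccc1O[Si](C(C)C)(C(C)C)C(C)C | intermediate
17 | caffeic acid, (E)-3-(3,4-dihydroxyphenyl)prop-2-enoic acid | OC(=O)/C=C/c1ccc(O)c(O)c1 | starting material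
18 | tert-butyldimethylsilyl (E)-3-[3,4-bis(tert-butyldimethylsilyloxy)phenyl]prop-2-enoate | CC(C)(C)[Si](C)(C)OC(=O)/C=C/c1ccc(O[Si](C)(C)C(C)(C)C)c(O[Si](C)(C)C(C)(C)C)c1 | intermediate (not isolated)
19 | (E)-3-[3,4-bis(tert-butyldimethylsilyloxy)phenyl]prop-2-enoic acid | OC(=O)/C=C/c1ccc(O[Si](C)(C)C(C)(C)C)c(O[Si](C)(C)C(C)(C)C)c1 | intermediate
20 | {(2R,3S,4S)-2-[3-methoxy-4-(triisopropylsilyloxy)phenyl]-4-[3-methoxy-4-(triisopropylsilyloxy)benzyl]oxolan-3-yl}methyl (E)-3-[3,4-bis(tert-butyldimethylsilyloxy)phenyl]prop-2-enoate | COc1cc(C[C@@H]2CO[C@@H](c3ccc(O[Si](C(C)C)(C(C)C)C(C)C)c(OC)c3)[C@@H]2COC(=O)/C=C/c2ccc(O[Si](C)(C)C(C)(C)C)c(O[Si](C)(C)C(C)(C)C)c2)ccc1O[Si](C(C)C)(C(C)C)C(C)C | intermediate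
21 | [(2R,3S,4S)-2-(4-hydroxy-3-methoxyphenyl)-4-[(4-hydroxy-3-methoxyphenyl)methyl]oxolan-3-yl]methyl (E)-3-(3,4-dihydroxyphenyl)prop-2-enoate | COc1cc(C[C@@H]2CO[C@@H](c3ccc(O)c(OC)c3)[C@@H]2COC(=O)/C=C/c2ccc(O)c(O)c2)ccc1O | target

## Step count and least certain steps

Total step count: 13. Longest linear sequence: 10 steps (1, 4, 5, 6, 7, 8, 9, 10, 12, 13).

**Step 8 (key step).** Three processes could spoil it:
- ionisation of the mixed acetal at the tether oxygen, followed by intermolecular capture of the freed cation, which would add the aryl carbon anti to C5 and block ring closure;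
- silylation of the lactone enolate on carbon instead of oxygen;
- incomplete facial control at C2, because the 5-endo geometry gives a loose transition state.

Fallback: this gives up the tether and uses the classical order of bond formation. It sets out from 10 and returns at 16.
- Hydrogenolysis of 10 (H2, Pd/C, EtOAc–AcOH) gives the hydroxy acid F1, which closes on mild acid to the β-benzyl lactone F2.
- The lithium enolate of F2 (LiN(SiMe3)2, THF, −78 °C) adds to aldehyde 2 anti to the benzyl group to give the aldol adduct F3. Its carbinol configuration is irrelevant.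
- LiBH4 opens the lactone to the triol F4.
- Catalytic camphorsulfonic acid in CH2Cl2 ionises the electron-rich benzylic alcohol, and the C5 hydroxyl captures the cation to close the tetrahydrofuran. Because the lactone oxygen is now on C5 and not on C7', the anti aldol maps onto the cis C9/C7' relationship of 16.

**Step 7.** The exchange may stop at an equilibrium mixture, continue to the symmetrical acetal of two molecules of 10, or be reversed by hydrolysis on silica. Prolonged acid could also translactonise 10.

Fallback: an irreversible alkylation replaces the equilibrium. It sets out from 3 and 10 and returns at 11. Acetyl chloride converts 3 (CH2Cl2, 0 °C) into the α-chloro ether F5, which is used at once to alkylate 10 in the presence of i-Pr2NEt at −40 °C.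

**Step 9.** Hydrogenolysis may not stop after the lactone C7'–O bond and may go on to cleave the C2–O1 benzylic ether, or it may stall on the hindered secondary position.

Fallback: radical deoxygenation replaces hydrogenolysis. It sets out from 14 and returns at 16, bypassing step 10.
- LiBH4 reduces the lactone to the diol F6.
- t-BuMe2SiCl and imidazole silylate the primary hydroxyl selectively to give the silyl ether F7.
- Phenyl chlorothionoformate and DMAP convert the benzylic alcohol into the thionocarbonate F8.
- Barton–McCombie reduction (Bu3SnH, AIBN, PhMe, 80 °C) gives the deoxygenated silyl ether F9.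
- PPTS in MeOH removes the alkyl TBS group while leaving the aryl TIPS ethers.

**Step 13.** With four silyl groups to remove, phenoxide formed transiently could cleave or transesterify the cinnamate, and the free catechol could oxidise during a slow reaction.

Fallback: the order of events is changed so that no ester is present during desilylation. It sets out from 16 and returns at 21. Bu4NF removes both TIPS groups to give the triol F10, and Mitsunobu esterification (PPh3, diisopropyl azodicarboxylate, THF) of its primary alcohol with unprotected caffeic acid 17 gives 21 directly. The carboxylic acid is by far the most acidic pronucleophile present.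

## Further compounds

F1 | step 8 | (S)-3-(hydroxymethyl)-4-[3-methoxy-4-(triisopropylsilyloxy)phenyl]butanoic acid | COc1cc(C[C@H](CO)CC(=O)O)ccc1O[Si](C(C)C)(C(C)C)C(C)C
F2 | step 8 | (S)-4-[3-methoxy-4-(triisopropylsilyloxy)benzyl]oxolan-2-one | COc1cc(C[C@@H]2COC(=O)C2)ccc1O[Si](C(C)C)(C(C)C)C(C)C
F3 | step 8 | (3R,4S)-3-{hydroxy[3-methoxy-4-(triisopropylsilyloxy)phenyl]methyl}-4-[3-methoxy-4-(triisopropylsilyloxy)benzyl]oxolan-2-one (3,4-trans, carbinol epimers) | COc1cc(C[C@@H]2COC(=O)[C@H]2C(O)c2ccc(O[Si](C(C)C)(C(C)C)C(C)C)c(OC)c2)ccc1O[Si](C(C)C)(C(C)C)C(C)C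
F4 | step 8 | (2S,3S)-2-{hydroxy[3-methoxy-4-(triisopropylsilyloxy)phenyl]methyl}-3-[3-methoxy-4-(triisopropylsilyloxy)benzyl]butane-1,4-diol (carbinol epimers) | COc1cc(C[C@H](CO)[C@@H](CO)C(O)c2ccc(O[Si](C(C)C)(C(C)C)C(C)C)c(OC)c2)ccc1O[Si](C(C)C)(C(C)C)C(C)C
F5 | step 7 | 4-[chloro(methoxy)methyl]-2-methoxy-1-(triisopropylsilyloxy)benzene | COc1cc(C(Cl)OC)ccc1O[Si](C(C)C)(C(C)C)C(C)C
F6 | step 9 | (R)-{(3S,4S,5R)-4-(hydroxymethyl)-5-[3-methoxy-4-(triisopropylsilyloxy)phenyl]oxolan-3-yl}[3-methoxy-4-(triisopropylsilyloxy)phenyl]methanol | COc1cc([C@H](O)[C@@H]2CO[C@@H](c3ccc(O[Si](C(C)C)(C(C)C)C(C)C)c(OC)c3)[C@@H]2CO)ccc1O[Si](C(C)C)(C(C)C)C(C)C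
F7 | step 9 | primary tert-butyldimethylsilyl ether of F6 | COc1cc([C@H](O)[C@@H]2CO[C@@H](c3ccc(O[Si](C(C)C)(C(C)C)C(C)C)c(OC)c3)[C@@H]2CO[Si](C)(C)C(C)(C)C)ccc1O[Si](C(C)C)(C(C)C)C(C)C
F8 | step 9 | O-phenyl thionocarbonate of the benzylic alcohol of F7 | COc1cc([C@H](OC(=S)Oc3ccccc3)[C@@H]2CO[C@@H](c3ccc(O[Si](C(C)C)(C(C)C)C(C)C)c(OC)c3)[C@@H]2CO[Si](C)(C)C(C)(C)C)ccc1O[Si](C(C)C)(C(C)C)C(C)C
F9 | step 9 | tert-butyldimethylsilyl ether of 16 | COc1cc(C[C@@H]2CO[C@@H](c3ccc(O[Si](C(C)C)(C(C)C)C(C)C)c(OC)c3)[C@@H]2CO[Si](C)(C)C(C)(C)C)ccc1O[Si](C(C)C)(C(C)C)C(C)C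
F10 | step 13 | 4-{(2R,3S,4S)-4-[(4-hydroxy-3-methoxyphenyl)methyl]-3-(hydroxymethyl)oxolan-2-yl}-2-methoxyphenol | COc1cc(C[C@@H]2CO[C@@H](c3ccc(O)c(OC)c3)[C@@H]2CO)ccc1O
A1 | alternative 1 | (5S)-5-{[(1S,2R,5S)-5-methyl-2-(propan-2-yl)cyclohexyl]oxy}furan-2(5H)-one | O=C1O[C@H](O[C@H]2C[C@@H](C)CC[C@@H]2C(C)C)C=C1
A2 | alternative 1 | 2-[4-(tert-butyldimethylsilyloxy)-3-methoxyphenyl]-1,3-dithiane | COc1cc(C2SCCCS2)ccc1O[Si](C)(C)C(C)(C)C
A3 | alternative 1 | 4-(tert-butyldimethylsilyloxy)-3-methoxybenzaldehyde | COc1cc(C=O)ccc1O[Si](C)(C)C(C)(C)C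
A4 | alternative 1 | trans α-(aryl hydroxymethyl)-β-(2-aryl-1,3-dithian-2-yl)-γ-menthyloxy butanolide (carbinol carbon unassigned) | O=C1O[C@H](O[C@H]2C[C@@H](C)CC[C@@H]2C(C)C)[C@@H](C2(c3ccc(O[Si](C)(C)C(C)(C)C)c(OC)c3)SCCCS2)[C@@H]1C(O)c1ccc(O[Si](C)(C)C(C)(C)C)c(OC)c1
A5 | alternative 2 | (bromomethyl)dimethylsilyl ether of the aryl carbinol on C3 of a (2R)-2-aryl-2,5-dihydrofuran (carbinol carbon unassigned) | COc1cc(C(O[Si](C)(C)CBr)C2=C[C@H](c3ccc(O[Si](C)(C)C(C)(C)C)c(OC)c3)OC2)ccc1O[Si](C)(C)C(C)(C)C
A6 | alternative 2 | cis-fused oxasilinane–tetrahydrofuran bicycle | COc1cc(C2O[Si](C)(C)C[C@H]3[C@H](c4ccc(O[Si](C)(C)C(C)(C)C)c(OC)c4)OC[C@@H]23)ccc1O[Si](C)(C)C(C)(C)C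
A7 | alternative 3 | (phenylseleno)methyl ether of the anti 1,4-diaryl-2-(silyloxymethyl)but-3-yn-1-ol | COc1cc(C#C[C@@H](CO[Si](C)(C)C(C)(C)C)[C@@H](OC[Se]c2ccccc2)c2ccc(O[Si](C)(C)C(C)(C)C)c(OC)c2)ccc1O[Si](C)(C)C(C)(C)C
A8 | alternative 3 | trans 2-aryl-3-(silyloxymethyl)-4-benzylidenetetrahydrofuran (alkene geometry unassigned) | COc1cc(C=C2CO[C@@H](c3ccc(O[Si](C)(C)C(C)(C)C)c(OC)c3)[C@@H]2CO[Si](C)(C)C(C)(C)C)ccc1O[Si](C)(C)C(C)(C)C
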